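**Strategy.** The trimer is cut at both C4–C6 bonds into 8-bromo-epicatechin and one bromine-capped catechin-type flavan-3,4-diol that serves twice. Ring C of that diol is grown from a dihydrobenzofuran: in a 3-hydroxy-2,3-dihydrobenzofuran-3-carbaldehyde an α-ketol shift moves C2 from the carbinol carbon (future C4) onto the formyl carbon (future C3). The step exploits the O1–C2(aryl) carbon as migrating group and the phloroglucinol ring A, which makes the C4 aryl ketone the thermodynamic sink; it delivers the six-membered ring, the trans C3 hydroxyl and the C4 carbonyl handle for both interflavan bonds at once. C2 is set by copper-catalysed propargylic etherification.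

Key step: step 7

Remark: the facial sense of the copper–pybox catalyst with this phenol is assumed; if it is opposite, the (S,S)-ligand is used and nothing else changes.
Remark: diol 12 serves as both the middle and the top unit; its C4 configuration (drawn 3,4-trans) is lost on ionisation and does not matter.

Step 1
Reactants: 1 3,5-bis(benzyloxy)phenol
Product: 2 3,5-bis(benzyloxy)-2-iodophenol
Conditions: NIS (1.0 equiv), CH2Cl2, −40 to 0 °C
Reagents that add atoms: N-iodosuccinimide, O=C1CCC(=O)N1I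
Why: Electrophilic aromatic iodination; the position next to the free hydroxyl is the less hindered of the activated sites and is statistically favoured, and any 4-iodo isomer is removed by chromatography.

Step 2
Reactants: 3 3,4-bis(benzyloxy)benzaldehyde
Product: 5 rac-1-[3,4-bis(benzyloxy)phenyl]prop-2-yn-1-yl acetate, via bromomagnesium propargylic alkoxide 4 (not isolated)
Conditions: HC≡CMgBr, THF, 0 °C; then Ac2O, 0 °C to rt
Reagents that add atoms: ethynylmagnesium bromide, C#C[Mg]Br; acetic anhydride, CC(=O)OC(C)=O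
Why: Grignard addition to the aldehyde and O-acylation of the magnesium alkoxide in the same flask; the centre is racemic here and is made uniform in step 3.

Step 3
Reactants: 2 3,5-bis(benzyloxy)-2-iodophenol; 5 rac-1-[3,4-bis(benzyloxy)phenyl]prop-2-yn-1-yl acetate
Product: 6 1,5-bis(benzyloxy)-3-({(1S)-1-[3,4-bis(benzyloxy)phenyl]prop-2-yn-1-yl}oxy)-2-iodobenzene
Conditions: (CuOTf)2·C6H6 (5 mol %), (R,R)-Ph-pybox (10 mol %), i-Pr2NEt (1.2 equiv), toluene, −20 °C
Reagents that add atoms: none
Why: Copper-catalysed enantioselective propargylic substitution: loss of acetate from the copper acetylide gives a copper allenylidene in which the old centre is erased, and the pybox ligand directs O-attack of the phenol to one face, setting the future C2 centre (S here) from both enantiomers of 5.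

Step 4
Reactants: 6 1,5-bis(benzyloxy)-3-({(1S)-1-[3,4-bis(benzyloxy)phenyl]prop-2-yn-1-yl}oxy)-2-iodobenzene
Product: 7 (2R)-4,6-bis(benzyloxy)-2-[3,4-bis(benzyloxy)phenyl]-3-methylidene-2,3-dihydro-1-benzofuran
Conditions: Bu3SnH (1.3 equiv), AIBN (10 mol %), benzene, 80 °C; filtered through basic alumina and used at once
Reagents that add atoms: none
Why: Tin hydride aryl radical cyclisation, 5-exo-dig onto the terminal alkyne, with the vinyl radical quenched by Bu3SnH; the stereocentre is not involved (its descriptor changes only by priority), and neutral conditions should keep the exocyclic alkene from isomerising to the aromatic benzofuran.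

Step 5
Reactants: 7 (2R)-4,6-bis(benzyloxy)-2-[3,4-bis(benzyloxy)phenyl]-3-methylidene-2,3-dihydro-1-benzofuran
Product: 8 (2R,3R)-4,6-bis(benzyloxy)-2-[3,4-bis(benzyloxy)phenyl]-3-(hydroxymethyl)-2,3-dihydro-1-benzofuran-3-ol
Conditions: OsO4 (2 mol %), NMO, pyridine (cat.), acetone–H2O, 0 °C
Reagents that add atoms: osmium tetroxide, O=[Os](=O)(=O)=O; N-methylmorpholine N-oxide, C[N+]1([O-])CCOCC1; water, O
Why: Catalytic syn-dihydroxylation of the electron-rich 1,1-disubstituted alkene; osmium should add to the face away from the C2 aryl group, placing the tertiary hydroxyl trans and the hydroxymethyl group cis to it.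

Step 6
Reactants: 8 (2R,3R)-4,6-bis(benzyloxy)-2-[3,4-bis(benzyloxy)phenyl]-3-(hydroxymethyl)-2,3-dihydro-1-benzofuran-3-ol
Product: 9 (2R,3S)-4,6-bis(benzyloxy)-2-[3,4-bis(benzyloxy)phenyl]-3-hydroxy-2,3-dihydro-1-benzofuran-3-carbaldehyde
Conditions: SO3·pyridine, DMSO, i-Pr2NEt, CH2Cl2, 0 °C
Reagents that add atoms: none
Why: Parikh–Doering oxidation takes the primary alcohol to the aldehyde under basic conditions; the tertiary benzylic hydroxyl cannot be oxidised and is not ionised.

Step 7
Reactants: 9 (2R,3S)-4,6-bis(benzyloxy)-2-[3,4-bis(benzyloxy)phenyl]-3-hydroxy-2,3-dihydro-1-benzofuran-3-carbaldehyde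
Product: 10 (2R,3R)-5,7-bis(benzyloxy)-2-[3,4-bis(benzyloxy)phenyl]-3-hydroxychroman-4-one (5,7,3′,4′-tetra-O-benzyltaxifolin)
Conditions: Al(Ot-Bu)3 (20 mol %), toluene, 40 °C
Reagents that add atoms: none
Why: The aluminium alkoxide of the tertiary hydroxyl chelates the formyl oxygen, and the ring bond from C2 to the carbinol carbon, held perpendicular to the carbonyl plane, shifts onto the formyl carbon while the carbinol carbon becomes the C4 ketone (α-ketol, or acyloin, rearrangement; the closest precedents are ring-enlarging α-ketol shifts of 1-hydroxycycloalkanecarbaldehydes and the D-homoannulation of 17-hydroxy-20-oxosteroids). No ring is closed by cyclisation: ring C arises by one-carbon ring expansion, the former formyl carbon being inserted between C2 and the old carbinol carbon. C2 migrates with retention, so the catalytically set centre is carried over unchanged. The new C3 centre is fixed by the syn-periplanar O–C–C=O chelate, in which C2 reaches the formyl face that puts the 3-hydroxyl trans to the C2 aryl group; this is also the more stable diequatorial isomer, so any cis isomer can settle to it by enolisation. The step needs migration of C2 rather than the ring A carbon and must avoid dehydration to the benzofuran: the shift is reversible and drains to the ketone conjugated with the 2,4,6-trioxygenated ring, the fused arene is poorly aligned for migration, and the non-acidic aluminium tert-butoxide (no transferable hydride) should not ionise the tertiary benzylic hydroxyl.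

Step 8
Reactants: 10 (2R,3R)-5,7-bis(benzyloxy)-2-[3,4-bis(benzyloxy)phenyl]-3-hydroxychroman-4-one
Product: 11 (2R,3S,4R)-5,7-bis(benzyloxy)-2-[3,4-bis(benzyloxy)phenyl]chromane-3,4-diol
Conditions: NaBH4, THF–MeOH, 0 °C
Reagents that add atoms: none
Why: Borohydride reduction of the aryl ketone; axial hydride delivery should give mainly the 3,4-trans diol.

Step 9
Reactants: 11 (2R,3S,4R)-5,7-bis(benzyloxy)-2-[3,4-bis(benzyloxy)phenyl]chromane-3,4-diol
Product: 12 (2R,3S,4R)-5,7-bis(benzyloxy)-2-[3,4-bis(benzyloxy)phenyl]-8-bromochromane-3,4-diol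
Conditions: NBS (1.05 equiv), CH2Cl2, −78 °C
Reagents that add atoms: N-bromosuccinimide, O=C1CCC(=O)N1Br
Why: Electrophilic aromatic bromination of ring A at C8, the more accessible of its two free positions (C6 lies between two benzyloxy groups); the bromine caps C8 so that later bonds can form only at C6.

Step 10
Reactants: 13 (−)-epicatechin
Product: 14 5,7,3′,4′-tetra-O-benzyl-(−)-epicatechin
Conditions: BnBr (4.4 equiv), K2CO3, DMF, 0 °C to rt
Reagents that add atoms: benzyl bromide, BrCc1ccccc1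
Why: Williamson etherification of the four phenols; the secondary 3-hydroxyl is not deprotonated by carbonate and stays free, and both stereocentres are untouched.

Step 11
Reactants: 14 5,7,3′,4′-tetra-O-benzyl-(−)-epicatechin
Product: 15 8-bromo-5,7,3′,4′-tetra-O-benzyl-(−)-epicatechin
Conditions: NBS (1.05 equiv), CH2Cl2, −78 °C
Reagents that add atoms: N-bromosuccinimide, O=C1CCC(=O)N1Br
Why: Regioselective electrophilic bromination at C8, leaving C6 as the only nucleophilic position of ring A.

Step 12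
Reactants: 12 (2R,3S,4R)-8-bromo-3,4-diol; 15 8-bromo-5,7,3′,4′-tetra-O-benzyl-(−)-epicatechin
Product: 16 [8-bromo-5,7,3′,4′-tetra-O-benzylcatechin]-(4α→6)-[8-bromo-5,7,3′,4′-tetra-O-benzylepicatechin]
Conditions: TiCl4 (1.0 equiv), CH2Cl2–THF, −78 to 0 °C; 15 in excess (3 equiv), 12 added slowly
Reagents that add atoms: none
Why: Lewis acid ionisation of the benzylic 4-hydroxyl gives the flavan-4-yl cation stabilised by the 5,7-dioxygenated ring A; Friedel–Crafts alkylation by C6 of 15, its only free ring A position, should occur trans to the 3-hydroxyl (4α, all ring C substituents equatorial), and slow addition keeps un-ionised 12 low so that its own C6 does not compete.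

Step 13
Reactants: 12 (2R,3S,4R)-8-bromo-3,4-diol; 16 the dimer of step 12
Product: 17 [8-bromo-5,7,3′,4′-tetra-O-benzylcatechin]-(4α→6)-[8-bromo-5,7,3′,4′-tetra-O-benzylcatechin]-(4α→6)-[8-bromo-5,7,3′,4′-tetra-O-benzylepicatechin]
Conditions: TiCl4 (1.5 equiv), CH2Cl2–THF, −78 to 0 °C; 16 in excess (2 equiv, recovered), 12 added slowly
Reagents that add atoms: none
Why: The same cation is taken up in a Friedel–Crafts alkylation by the only unsubstituted ring A position of 16, C6 of its catechin unit (C8 brominated, the epicatechin ring fully substituted), which fixes the 4→6 regiochemistry; attack trans to the 3-hydroxyl should again give the 4α bond.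

Step 14
Reactants: 17 the tribromo dodeca-O-benzyl trimer
Product: 18 catechin-(4α→6)-catechin-(4α→6)-epicatechin (CNP0163146.3)
Conditions: H2 (1 atm), Pd(OH)2/C, Et3N (3.3 equiv), THF–MeOH–H2O, rt
Reagents that add atoms: none
Why: Catalytic hydrogenolysis removes the three aryl bromides and the twelve benzyl ethers in one operation; triethylamine takes up HBr so that the acid-labile interflavan bonds survive, and no stereocentre is affected.

**Compound list**

1 | 3,5-bis(benzyloxy)phenol | Oc1cc(OCc2ccccc2)cc(OCc2ccccc2)c1 | starting material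
2 | 3,5-bis(benzyloxy)-2-iodophenol | Oc1cc(OCc2ccccc2)cc(OCc2ccccc2)c1I | intermediate
3 | 3,4-bis(benzyloxy)benzaldehyde | O=Cc1ccc(OCc2ccccc2)c(OCc2ccccc2)c1 | starting material
4 | bromomagnesium 1-[3,4-bis(benzyloxy)phenyl]prop-2-yn-1-olate (racemic) | C#CC(O[Mg]Br)c1ccc(OCc2ccccc2)c(OCc2ccccc2)c1 | intermediate (not isolated)
5 | rac-1-[3,4-bis(benzyloxy)phenyl]prop-2-yn-1-yl acetate | CC(=O)OC(C#C)c1ccc(OCc2ccccc2)c(OCc2ccccc2)c1 | intermediate
6 | 1,5-bis(benzyloxy)-3-({(1S)-1-[3,4-bis(benzyloxy)phenyl]prop-2-yn-1-yl}oxy)-2-iodobenzene | C#C[C@H](Oc1cc(OCc2ccccc2)cc(OCc2ccccc2)c1I)c1ccc(OCc2ccccc2)c(OCc2ccccc2)c1 | intermediate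
7 | (2R)-4,6-bis(benzyloxy)-2-[3,4-bis(benzyloxy)phenyl]-3-methylidene-2,3-dihydro-1-benzofuran | C=C1c2c(OCc3ccccc3)cc(OCc3ccccc3)cc2O[C@@H]1c1ccc(OCc2ccccc2)c(OCc2ccccc2)c1 | intermediate
8 | (2R,3R)-4,6-bis(benzyloxy)-2-[3,4-bis(benzyloxy)phenyl]-3-(hydroxymethyl)-2,3-dihydro-1-benzofuran-3-ol | OC[C@]1(O)c2c(OCc3ccccc3)cc(OCc3ccccc3)cc2O[C@@H]1c1ccc(OCc2ccccc2)c(OCc2ccccc2)c1 | intermediate
9 | (2R,3S)-4,6-bis(benzyloxy)-2-[3,4-bis(benzyloxy)phenyl]-3-hydroxy-2,3-dihydro-1-benzofuran-3-carbaldehyde | O=C[C@]1(O)c2c(OCc3ccccc3)cc(OCc3ccccc3)cc2O[C@@H]1c1ccc(OCc2ccccc2)c(OCc2ccccc2)c1 | intermediate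
10 | (2R,3R)-5,7-bis(benzyloxy)-2-[3,4-bis(benzyloxy)phenyl]-3-hydroxychroman-4-one | O[C@H]1C(=O)c2c(OCc3ccccc3)cc(OCc3ccccc3)cc2O[C@@H]1c1ccc(OCc2ccccc2)c(OCc2ccccc2)c1 | intermediate
11 | (2R,3S,4R)-5,7-bis(benzyloxy)-2-[3,4-bis(benzyloxy)phenyl]chromane-3,4-diol | O[C@H]1[C@H](O)c2c(OCc3ccccc3)cc(OCc3ccccc3)cc2O[C@@H]1c1ccc(OCc2ccccc2)c(OCc2ccccc2)c1 | intermediate
12 | (2R,3S,4R)-5,7-bis(benzyloxy)-2-[3,4-bis(benzyloxy)phenyl]-8-bromochromane-3,4-diol | O[C@H]1[C@H](O)c2c(OCc3ccccc3)cc(OCc3ccccc3)c(Br)c2O[C@@H]1c1ccc(OCc2ccccc2)c(OCc2ccccc2)c1 | intermediate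
13 | (−)-epicatechin, (2R,3R) | O[C@@H]1Cc2c(O)cc(O)cc2O[C@@H]1c1ccc(O)c(O)c1 | starting material
14 | 5,7,3′,4′-tetra-O-benzyl-(−)-epicatechin | O[C@@H]1Cc2c(OCc3ccccc3)cc(OCc3ccccc3)cc2O[C@@H]1c1ccc(OCc2ccccc2)c(OCc2ccccc2)c1 | intermediate
15 | 8-bromo-5,7,3′,4′-tetra-O-benzyl-(−)-epicatechin | O[C@@H]1Cc2c(OCc3ccccc3)cc(OCc3ccccc3)c(Br)c2O[C@@H]1c1ccc(OCc2ccccc2)c(OCc2ccccc2)c1 | intermediate
16 | [8-bromo-tetra-O-benzylcatechin]-(4α→6)-[8-bromo-tetra-O-benzylepicatechin] | O[C@H]1[C@H](c2c(OCc3ccccc3)c3C[C@@H](O)[C@@H](c4ccc(OCc5ccccc5)c(OCc5ccccc5)c4)Oc3c(Br)c2OCc2ccccc2)c2c(OCc3ccccc3)cc(OCc3ccccc3)c(Br)c2O[C@@H]1c1ccc(OCc2ccccc2)c(OCc2ccccc2)c1 | intermediate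
17 | [8-bromo-tetra-O-benzylcatechin]-(4α→6)-[8-bromo-tetra-O-benzylcatechin]-(4α→6)-[8-bromo-tetra-O-benzylepicatechin] | O[C@H]1[C@H](c2c(OCc3ccccc3)c3[C@@H](c4c(OCc5ccccc5)c5C[C@@H](O)[C@@H](c6ccc(OCc7ccccc7)c(OCc7ccccc7)c6)Oc5c(Br)c4OCc4ccccc4)[C@H](O)[C@@H](c4ccc(OCc5ccccc5)c(OCc5ccccc5)c4)Oc3c(Br)c2OCc2ccccc2)c2c(OCc3ccccc3)cc(OCc3ccccc3)c(Br)c2O[C@@H]1c1ccc(OCc2ccccc2)c(OCc2ccccc2)c1 | intermediate
18 | catechin-(4α→6)-catechin-(4α→6)-epicatechin (CNP0163146.3) | Oc1cc(O)c2c(c1)O[C@H](c1ccc(O)c(O)c1)[C@@H](O)[C@@H]2c1c(O)cc2c(c1O)[C@@H](c1c(O)cc3c(c1O)C[C@@H](O)[C@@H](c1ccc(O)c(O)c1)O3)[C@H](O)[C@@H](c1ccc(O)c(O)c1)O2 | target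

**Step count.** Total: 14 steps. Longest linear sequence: 11 steps (steps 2–9, then 12–14).

**Steps most likely to fail**

1. Step 7. The tertiary benzylic carbinol may lose water with aromatisation to the benzofuran, the ring A carbon may migrate in place of C2, or the aldehyde may disproportionate on aluminium.

2. Step 3. The electron-rich phenol ring may be alkylated at carbon instead of oxygen, and uncatalysed ionisation of the electron-rich propargylic acetate may erode the enantiomeric purity. Fallback, setting out from 5, in which the centre is bought by resolution and transferred by SN2 inversion: kinetic resolution with Candida antarctica lipase B (with mild methanolysis of the acetate fraction if needed) secures (R)-1-[3,4-bis(benzyloxy)phenyl]prop-2-yn-1-ol F1. Mitsunobu etherification of F1 with phenol 2 (PPh3, DIAD, toluene, −20 °C) should give 6 with inversion, where the route is rejoined.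

3. Step 13. The cation from 12 may be intercepted by C6 of a second molecule of 12, and the hindered, brominated ring of 16 may react slowly. Fallback, setting out from 11, with a fully capped electrophile that cannot act as a nucleophile and can therefore be used in excess: NBS (2.1 equiv) should give (2R,3S,4R)-5,7-bis(benzyloxy)-2-[3,4-bis(benzyloxy)phenyl]-6,8-dibromochromane-3,4-diol F2. TiCl4-mediated coupling of F2 with 16 should give the tetrabromo dodeca-O-benzyl trimer F3, and hydrogenolysis as in step 14 returns to the route at 18.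

Further compounds
F1 | step 3 | (R)-1-[3,4-bis(benzyloxy)phenyl]prop-2-yn-1-ol | C#C[C@@H](O)c1ccc(OCc2ccccc2)c(OCc2ccccc2)c1
F2 | step 13 | (2R,3S,4R)-5,7-bis(benzyloxy)-2-[3,4-bis(benzyloxy)phenyl]-6,8-dibromochromane-3,4-diol | O[C@H]1[C@H](O)c2c(OCc3ccccc3)c(Br)c(OCc3ccccc3)c(Br)c2O[C@@H]1c1ccc(OCc2ccccc2)c(OCc2ccccc2)c1
F3 | step 13 | [6,8-dibromo-tetra-O-benzylcatechin]-(4α→6)-[8-bromo-tetra-O-benzylcatechin]-(4α→6)-[8-bromo-tetra-O-benzylepicatechin] | O[C@H]1[C@H](c2c(OCc3ccccc3)c3[C@@H](c4c(OCc5ccccc5)c5C[C@@H](O)[C@@H](c6ccc(OCc7ccccc7)c(OCc7ccccc7)c6)Oc5c(Br)c4OCc4ccccc4)[C@H](O)[C@@H](c4ccc(OCc5ccccc5)c(OCc5ccccc5)c4)Oc3c(Br)c2OCc2ccccc2)c2c(OCc3ccccc3)c(Br)c(OCc3ccccc3)c(Br)c2O[C@@H]1c1ccc(OCc2ccccc2)c(OCc2ccccc2)c1
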